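## The problem

Selaginellin F is built on one benzene ring (ring A) that carries four substituents in a row: a hydroxymethyl group on C5, a (4-hydroxyphenyl)ethynyl group (ring E) on C6, the diarylmethylidene carbon Cq on C1 and a 2,4-dihydroxyphenyl ring (ring D) on C2. C3 and C4 are unsubstituted. Cq is bonded to a 4-hydroxyphenyl ring (ring B) and, through a double bond, to a cyclohexa-2,5-dienone (ring C), so the chromophore is a p-quinone methide of the fuchsone type. There is no stereocenter, and the exocyclic double bond has no configuration because ring C is symmetric and rings B and C exchange roles by tautomerism. The task is therefore regiochemical: four different groups must be placed on adjacent carbons, and the two most hindered bonds, C1–Cq and C6–alkyne, are next to each other. The quinone methide adds nucleophiles and hydrides and has to be made last. The diarylalkyne rules out hydrogenolysis and can be attacked by the neighbouring C5 oxygen under base or soft metals. The benzylic alcohol, four free phenols and the ring D ortho hydroxyl, which lies within reach of Cq, limit the acids, bases and oxidants usable at the end. The structure opens up because Cq bears two identical para-oxygenated aryl groups and sits ortho to a biaryl bond whose other ring has an ortho oxygen, so Cq can be a carbonyl carbon tied to that oxygen as a six-membered lactone. In that 6H-benzo[c]chromen-6-one, C1 and C2 of ring A are C3 and C4 of a 7-oxygenated coumarin, the unsubstituted C3–C4 unit is a vinyl group on the coumarin, and C5–C6, with a formyl-level carbon and an alkynyl group, are the two carbons of an ynal triple bond.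

## Retrosynthesis

**Quinone methide.** Adding water across the Cq=ring C double bond and capping the oxygens turns target 23 into triarylcarbinol 22. In 22, rings B and C are the same 4-(methoxymethoxy)phenyl group, ring E and the para oxygen of ring D carry methoxymethyl ethers, the C5 hydroxymethyl is a silyl ether and the ring D ortho hydroxyl is free. This is preferred to carrying the quinone methide through earlier steps, where it would not survive. Every protecting group in 22 is acid-labile and the carbinol ionizes in acid, so one acid treatment must remove five groups and dehydrate.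

**Both Cq–aryl bonds.** The bonds from Cq to rings B and C are cut together. Since the two rings are identical at this stage, Cq becomes a carboxyl carbon, and tying it to the ring D ortho oxygen makes it the lactone carbonyl of benzo[c]chromenone 17. The nucleophile is aryllithium 20, made from bromide 19, which is one step from 4-bromophenol 18. A ketone precursor would need the two rings introduced one at a time, and an open ester would leave the ring D oxygen to be protected separately; the lactone does both jobs. The cut removes two rings and fourteen carbons. The forward step must add twice, through ketone 21, at a carbonyl flanked by an aryl and an alkynyl group, without touching the alkyne.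

**Oxidation level at C5.** Silyl ether 17 comes from alcohol 16, and 16 from aldehyde 15. The aldehyde is wanted in 15 because it is the activating group of the ring-forming step. It has to be reduced and capped before the aryllithium step, since a free alkoxide would sit beside the triple bond.

**Ring A (key disconnection).** Ring A of 15 is cut at C6a–C7 and C8–C9 (ring A bonds C1–C6 and C4–C5), a retro-(4+2) that leaves coumarin diene 6 and diynal 13.
- Cutting here, and not at the biaryl bond or the aryl–alkyne bond, forms the crowded C1–C6 bond while the ring is made, with the arylethynyl group already in place. It also divides 15 into two pieces of similar size.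
- With a bare vinyl group the orientation would rest on a balance: the 7-alkoxyaryl ring on coumarin C4 favours bonding of C3 to the alkynyl-bearing carbon, while the lactone carbonyl on C3 favours the opposite.
- The diene therefore carries an ethoxy group on the vinyl terminus. As a 1-alkoxydiene it directs its far end, coumarin C3, to the β-carbon of the ynal, in concert with the aryl ring.
- In cycloadduct 14 the ethoxy group is the leaving group, so ring A aromatizes by loss of ethanol and no dehydrogenation is needed.
- An amino donor would orient equally well, but the amine set free would add to the ynal.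
- The forward reaction must pick the aldehyde-conjugated triple bond of 13 and must spare a sensitive diynal at the temperature the diene needs.

**Diene.** The bond between coumarin C4 and the ethoxyvinyl group is cut to enol triflate 4 and the commercial (E)-boronate 5; the cross-coupling fixes the diene geometry. Triflate 4 comes from 4-hydroxycoumarin 3. Compound 3 is opened at the lactone C–O bond and at C2–C3 to acetophenone 2 and a carbonate carbon, which becomes Cq of the target. Ether 2 is the selectively protected form of 2,4-dihydroxyacetophenone 1. Building the coumarin this way puts the protecting group on before the second acidic hydroxyl exists, so two hydroxyls never have to be told apart on a coumarin.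

**Dienophile.** Diynal 13 is the oxidation product of diynol 12, whose central sp–sp bond is cut to arylacetylene 9 and bromoalkyne 11. Alkyne 9 comes from aldehyde 8 by one-carbon homologation, and 8 from 4-hydroxybenzaldehyde 7; 11 is the bromination product of propargyl alcohol 10. A heterocoupling is chosen over an oxidative coupling of two terminal alkynes because only it gives the unsymmetrical diyne alone. The aldehyde is unveiled last because 13 is the least stable compound of the branch.

## Roads not taken

**Alternative 1:** Ring A is bought as a benzene, and the C6–alkyne and C1–Cq bonds are made in one flask on an aryne; ring D is attached later by cross-coupling at C2, whose oxygen serves as the directing group.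
- Forward key step: a hindered lithium amide removes the hydrogen between chlorine and the aryl ether oxygen of aryl chloride A2. Loss of lithium chloride gives the aryne, the lithium acetylide of alkyne A3 adds at the carbon remote from the oxygen, and the resulting aryllithium is trapped by a chloroformate to give benzoate A1.
- Merits: three adjacent substituents are set from a simple 1,2,4-trisubstituted benzene, the orientation follows from a well-understood inductive effect, and no diynal is needed.
- Weak points: acetylides are sluggish aryne nucleophiles and compete with the amide base. The acetylide must enter ortho to the protected hydroxymethyl group. The chloroformate meets two organolithiums. Afterwards the aryl acetal must be cleaved beside an alkyl acetal, triflated, and coupled with a 2,4-dioxygenated arylboron reagent next to the ester, and the ring D ortho oxygen needs its own protection.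
- Comparison: this road reaches a fully substituted ring A in fewer steps and its regiochemistry is more certain. The chosen plan sets against it that the biaryl bond and the Cq–oxygen tie exist before ring A does, so no coupling is needed beside a hindered ester, and that only two operations separate 15 from the aryllithium step.

**Alternative 2:** Three bonds of ring A (C1–C2, C3–C4, C5–C6) are cut at once, so that all six carbons come from three triple bonds, two of them linked by the future lactone ester.
- Forward key step: with CpCo(CO)2 under irradiation, aryl diynoate A5 forms a cobaltacycle from its ester-linked triple bonds, closing the lactone ring, and takes up silylated propargyl ether A6 to give benzo[c]chromenone A4.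
- Merits: ring A and the lactone ring are formed in one operation, and the C1–C2 bond is made intramolecularly.
- Weak points: A5 is an aryl ester of a diynoic acid, which is electrophilic and prefers an ester conformation that holds the two alkynes apart. Its conjugated diyne offers the metal two triple bonds. The orientation of A6 rests only on the size of the silyl group. Self-trimerization competes, and the silyl group of A4 must then be removed in an extra step.
- Comparison: in bonds per step this road is better, and A4 would reach silyl ether 17 in about the same number of steps. The chosen plan sets against it one orientation question in place of three selectivity questions, and a metal-free ring formation.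

**Alternative 3:** Ring A bonds C4–C5 and C1–C2 are cut, and the aryl–alkyne bond is made afterwards from a C6 hydroxyl.
- Forward key step: chromone A8, activated by a silyl triflate, is attacked at its C2 by the terminal carbon of bis(silyl enol ether) A9. An amine base in ethanol then opens the pyranone, closes ring A by aldol condensation and closes the lactone to give hydroxybenzo[c]chromenone A7.
- Merits: the orientation is fixed by connectivity, domino reactions of this kind are established on chromones, there is no diynal, and ring E could be varied late.
- Weak points: the reacting terminus of A9 is substituted. The open-chain intermediate is a β-silyloxy ketone that can lose silanolate under the basic conditions. The 7-silyloxy group lowers the electrophilicity of the activated chromone and may itself be cleaved in ethanol. A7 still needs triflation and a coupling at a carbon between the lactone carbonyl and the protected hydroxymethyl group.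
- Comparison: in regiochemical certainty this road is better than the chosen one and its precedent is at least equal. The chosen plan sets against it convergence: the arylethynyl arm arrives in the ring-forming step, two later steps are saved, and no β-silyloxy ketone is exposed to base.

Key step: step 10

Remark on the chemistry: the target is taken as the open quinone methide of the SMILES; the ring-closed 6,6-diaryl-6H-benzo[c]chromene that addition of the ring D ortho hydroxyl to Cq would give is assumed to re-ionize in acid and to be the less stable isomer.

## Route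

Step 1
Reactants: 1 1-(2,4-dihydroxyphenyl)ethan-1-one
Product: 2 1-[2-hydroxy-4-(methoxymethoxy)phenyl]ethan-1-one
Conditions: MOMCl (1.1 equiv), K2CO3, acetone, 0 °C to rt
Reagents that add atoms: chloromethyl methyl ether, COCCl
Why: Williamson-type O-alkylation; the 2-hydroxyl is held in a hydrogen bond to the acetyl carbonyl and is the weaker nucleophile, so the 4-phenoxide should react selectively.

Step 2
Reactants: 2 1-[2-hydroxy-4-(methoxymethoxy)phenyl]ethan-1-one
Product: 3 4-hydroxy-7-(methoxymethoxy)-2H-chromen-2-one
Conditions: NaH (4 equiv), (EtO)2CO, toluene, 110 °C; then cold 1 M HCl to pH 3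
Reagents that add atoms: diethyl carbonate, CCOC(=O)OCC
Why: Claisen-type C-acylation of the ketone enolate by the carbonate followed by lactonization of the phenoxide, the standard 4-hydroxycoumarin synthesis; the product rests as its sodium enolate until the brief cold acid quench, which the aryl acetal should survive.

Step 3
Reactants: 3 4-hydroxy-7-(methoxymethoxy)-2H-chromen-2-one
Product: 4 7-(methoxymethoxy)-2-oxo-2H-chromen-4-yl trifluoromethanesulfonate
Conditions: Tf2O, Et3N, CH2Cl2, −20 °C
Reagents that add atoms: trifluoromethanesulfonic anhydride, FC(F)(F)S(=O)(=O)OS(=O)(=O)C(F)(F)F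
Why: O-sulfonylation of a vinylogous carboxylic acid (enol triflate formation); the 4-oxygen is the only acidic site.

Step 4
Reactants: 4 7-(methoxymethoxy)-2-oxo-2H-chromen-4-yl trifluoromethanesulfonate; 5 2-[(E)-2-ethoxyethenyl]-4,4,5,5-tetramethyl-1,3,2-dioxaborolane
Product: 6 4-[(E)-2-ethoxyethenyl]-7-(methoxymethoxy)-2H-chromen-2-one
Conditions: Pd(PPh3)4 (5 mol%), K3PO4, 1,4-dioxane/H2O (10:1), 70 °C
Reagents that add atoms: none
Why: Suzuki–Miyaura coupling; the vinylogous acyl triflate adds readily to zerovalent palladium, and transmetalation and reductive elimination retain the alkene geometry, so the E configuration of 5 is carried into the diene.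

Step 5
Reactants: 7 4-hydroxybenzaldehyde
Product: 8 4-(methoxymethoxy)benzaldehyde
Conditions: MOMCl, i-Pr2NEt, CH2Cl2, 0 °C to rt
Reagents that add atoms: chloromethyl methyl ether, COCCl
Why: Acetal protection of a phenol (methoxymethyl ether formation) under amine base.

Step 6
Reactants: 8 4-(methoxymethoxy)benzaldehyde
Product: 9 1-ethynyl-4-(methoxymethoxy)benzene
Conditions: dimethyl (1-diazo-2-oxopropyl)phosphonate, K2CO3, MeOH, rt
Reagents that add atoms: dimethyl (1-diazo-2-oxopropyl)phosphonate, CC(=O)C(=[N+]=[N-])P(=O)(OC)OC
Why: Seyferth–Gilbert homologation with the Ohira–Bestmann reagent; methanolysis frees the diazomethylphosphonate anion, which turns the aldehyde into the terminal alkyne, and the carbonate base leaves the acetal untouched.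

Step 7
Reactants: 10 prop-2-yn-1-ol
Product: 11 3-bromoprop-2-yn-1-ol
Conditions: NBS, AgNO3 (10 mol%), acetone, rt
Reagents that add atoms: N-bromosuccinimide, O=C1CCC(=O)N1Br
Why: Silver-catalysed electrophilic bromination of a terminal alkyne through the silver acetylide; the free hydroxyl does not interfere.

Step 8
Reactants: 9 1-ethynyl-4-(methoxymethoxy)benzene; 11 3-bromoprop-2-yn-1-ol
Product: 12 5-[4-(methoxymethoxy)phenyl]penta-2,4-diyn-1-ol
Conditions: CuCl (5 mol%), NH2OH·HCl (20 mol%), n-BuNH2 (30% aq), MeOH, 0 °C, slow addition of 11
Reagents that add atoms: none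
Why: Cadiot–Chodkiewicz coupling of the monovalent copper acetylide of 9 with the bromoalkyne; hydroxylamine keeps the copper monovalent and so suppresses Glaser-type homocoupling.

Step 9
Reactants: 12 5-[4-(methoxymethoxy)phenyl]penta-2,4-diyn-1-ol
Product: 13 5-[4-(methoxymethoxy)phenyl]penta-2,4-diynal
Conditions: activated MnO2 (15 equiv), CH2Cl2, rt; filtration through Celite, used at once
Reagents that add atoms: none
Why: Heterogeneous oxidation of a propargylic alcohol by MnO2; the medium is neutral, over-oxidation is not expected, and work-up by filtration suits the sensitive diynal.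

Step 10
Reactants: 6 4-[(E)-2-ethoxyethenyl]-7-(methoxymethoxy)-2H-chromen-2-one; 13 5-[4-(methoxymethoxy)phenyl]penta-2,4-diynal
Product: 15 3-(methoxymethoxy)-7-{[4-(methoxymethoxy)phenyl]ethynyl}-6-oxo-6H-benzo[c]chromene-8-carbaldehyde, via ethoxy dihydro cycloadduct 14 (not isolated)
Conditions: 6 (1.3 equiv), BHT (5 mol%), toluene, 90 °C, slow addition of 13, argon, dark; then DBU (0.2 equiv), rt
Reagents that add atoms: none
Why: The diene is the coumarin C3=C4 bond with the (E)-2-ethoxyvinyl group, whose s-cis rotamer is the accessible one because the other pushes the vinyl terminus against the peri hydrogen at C5; it should add thermally, in a concerted but asynchronous normal-demand Diels–Alder reaction, across the aldehyde-conjugated triple bond of 13, closing ring A by intermolecular (4+2) cycloaddition (product bonds C6a–C7 and C8–C9, ring A bonds C1–C6 and C4–C5). The closest known reactions are the Diels–Alder additions of 4-vinyl- and 4-styrylcoumarins to acetylenic dienophiles that lead to benzo[c]chromen-6-ones, and the aromatizing cycloadditions of 1-alkoxybutadienes with ynals and propiolates. Orientation is the selectivity that matters: the ethoxy group on the vinyl terminus and the 7-alkoxyaryl ring on C4 both make coumarin C3 the nucleophilic end of the diene (bonding there leaves an allyl cation capped by the ethoxy oxygen and the electron-rich ring), which should outweigh the weak opposite preference of the lactone carbonyl, so C3 bonds to the alkynyl-bearing β-carbon of the ynal and the ethoxy-bearing carbon to the formyl-bearing α-carbon. Site selectivity follows from activation: only the triple bond conjugated to the aldehyde is electron-poor enough, while the distal triple bond of 13 and the diarylalkyne of the product are not, and without a Lewis acid the aldehyde carbonyl should not act as a heterodienophile. Adduct 14 forms as the cis racemate by suprafacial addition to the E diene, but both stereocenters are erased at once: the C6a hydrogen is acidic (α to the lactone carbonyl and vinylogously α to the aldehyde), and catalytic DBU should trigger a vinylogous E1cB loss of ethoxide from C9, so ethanol leaves and ring A aromatizes without an oxidant. No stereocenter remains in 15.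

Step 11
Reactants: 15 3-(methoxymethoxy)-7-{[4-(methoxymethoxy)phenyl]ethynyl}-6-oxo-6H-benzo[c]chromene-8-carbaldehyde
Product: 16 8-(hydroxymethyl)-3-(methoxymethoxy)-7-{[4-(methoxymethoxy)phenyl]ethynyl}-6H-benzo[c]chromen-6-one
Conditions: NaBH4, THF/MeOH (4:1), −20 to 0 °C; sat. aq NH4Cl
Reagents that add atoms: none
Why: Chemoselective borohydride reduction; at low temperature the aldehyde is reduced far faster than the aryl lactone, and the alkyne is inert to the hydride.

Step 12
Reactants: 16 8-(hydroxymethyl)-3-(methoxymethoxy)-7-{[4-(methoxymethoxy)phenyl]ethynyl}-6H-benzo[c]chromen-6-one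
Product: 17 8-({[tert-butyl(dimethyl)silyl]oxy}methyl)-3-(methoxymethoxy)-7-{[4-(methoxymethoxy)phenyl]ethynyl}-6H-benzo[c]chromen-6-one
Conditions: TBSCl, imidazole, DMF, rt
Reagents that add atoms: tert-butyl(chloro)dimethylsilane, CC(C)(C)[Si](C)(C)Cl
Why: Silylation of a primary alcohol; the silyl ether ensures that no alkoxide sits beside the triple bond or consumes aryllithium in the next step.

Step 13
Reactants: 18 4-bromophenol
Product: 19 1-bromo-4-(methoxymethoxy)benzene
Conditions: MOMCl, i-Pr2NEt, CH2Cl2, 0 °C to rt
Reagents that add atoms: chloromethyl methyl ether, COCCl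
Why: Acetal protection of a phenol (methoxymethyl ether formation).

Step 14
Reactants: 17 8-({[tert-butyl(dimethyl)silyl]oxy}methyl)-3-(methoxymethoxy)-7-{[4-(methoxymethoxy)phenyl]ethynyl}-6H-benzo[c]chromen-6-one; 19 1-bromo-4-(methoxymethoxy)benzene
Product: 22 {3-({[tert-butyl(dimethyl)silyl]oxy}methyl)-6-[2-hydroxy-4-(methoxymethoxy)phenyl]-2-{[4-(methoxymethoxy)phenyl]ethynyl}phenyl}bis[4-(methoxymethoxy)phenyl]methanol, via aryllithium 20 (not isolated), via lithium phenoxide ketone 21 (not isolated)
Conditions: 19 (3.3 equiv), n-BuLi (3.2 equiv), THF, −78 °C; then 17, −78 to 0 °C; sat. aq NH4Cl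
Reagents that add atoms: none
Why: Bromine–lithium exchange gives 20; its first addition opens the aryl lactone with loss of the ring D phenoxide to give ketone 21, and the second addition gives the triarylmethoxide (double addition of an organolithium to a lactone, as in carbinol syntheses from benzo[c]chromen-6-ones). At these temperatures the diarylalkyne, the acetals and the silyl ether should not react.

Step 15
Reactants: 22 {3-({[tert-butyl(dimethyl)silyl]oxy}methyl)-6-[2-hydroxy-4-(methoxymethoxy)phenyl]-2-{[4-(methoxymethoxy)phenyl]ethynyl}phenyl}bis[4-(methoxymethoxy)phenyl]methanol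
Product: 23 selaginellin F, 4-[{6-(2,4-dihydroxyphenyl)-3-(hydroxymethyl)-2-[(4-hydroxyphenyl)ethynyl]phenyl}(4-hydroxyphenyl)methylidene]cyclohexa-2,5-dien-1-one
Conditions: HCl (3 M aq), MeOH/THF (2:1), rt to 40 °C, argon; then phosphate buffer pH 6
Reagents that add atoms: none
Why: Acid-mediated global deprotection and dehydration: the four acetals and the silyl ether are cleaved and the carbinol ionizes to a cation stabilized by two para-oxygenated rings, which loses a phenolic proton to give the p-quinone methide (fuchsone formation from a 4-hydroxytrityl alcohol). An ether formed by capture of the cation by the ring D hydroxyl is a trityl aryl ether that should re-ionize under the same conditions.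

## Compound list

1 | 1-(2,4-dihydroxyphenyl)ethan-1-one | CC(=O)c1ccc(O)cc1O | starting material
2 | 1-[2-hydroxy-4-(methoxymethoxy)phenyl]ethan-1-one | CC(=O)c1ccc(OCOC)cc1O | intermediate
3 | 4-hydroxy-7-(methoxymethoxy)-2H-chromen-2-one | O=c1cc(O)c2ccc(OCOC)cc2o1 | intermediate
4 | 7-(methoxymethoxy)-2-oxo-2H-chromen-4-yl trifluoromethanesulfonate | O=c1cc(OS(=O)(=O)C(F)(F)F)c2ccc(OCOC)cc2o1 | intermediate
5 | 2-[(E)-2-ethoxyethenyl]-4,4,5,5-tetramethyl-1,3,2-dioxaborolane | CCO/C=C/B1OC(C)(C)C(C)(C)O1 | starting material
6 | 4-[(E)-2-ethoxyethenyl]-7-(methoxymethoxy)-2H-chromen-2-one | CCO/C=C/c1cc(=O)oc2cc(OCOC)ccc12 | intermediate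
7 | 4-hydroxybenzaldehyde | O=Cc1ccc(O)cc1 | starting material
8 | 4-(methoxymethoxy)benzaldehyde | COCOc1ccc(C=O)cc1 | intermediate
9 | 1-ethynyl-4-(methoxymethoxy)benzene | C#Cc1ccc(OCOC)cc1 | intermediate
10 | prop-2-yn-1-ol | C#CCO | starting material
11 | 3-bromoprop-2-yn-1-ol | OCC#CBr | intermediate
12 | 5-[4-(methoxymethoxy)phenyl]penta-2,4-diyn-1-ol | OCC#CC#Cc1ccc(OCOC)cc1 | intermediate
13 | 5-[4-(methoxymethoxy)phenyl]penta-2,4-diynal | O=CC#CC#Cc1ccc(OCOC)cc1 | intermediate
14 | cis-9-ethoxy-3-(methoxymethoxy)-7-{[4-(methoxymethoxy)phenyl]ethynyl}-6-oxo-6a,9-dihydro-6H-benzo[c]chromene-8-carbaldehyde (racemic; 6a-H and 9-H on the same face; one enantiomer drawn) | CCO[C@H]1C=C2c3ccc(OCOC)cc3OC(=O)[C@H]2C(C#Cc2ccc(OCOC)cc2)=C1C=O | intermediate (not isolated)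
15 | 3-(methoxymethoxy)-7-{[4-(methoxymethoxy)phenyl]ethynyl}-6-oxo-6H-benzo[c]chromene-8-carbaldehyde | O=Cc1ccc2c(c1C#Cc3ccc(OCOC)cc3)c(=O)oc4cc(OCOC)ccc24 | intermediate
16 | 8-(hydroxymethyl)-3-(methoxymethoxy)-7-{[4-(methoxymethoxy)phenyl]ethynyl}-6H-benzo[c]chromen-6-one | OCc1ccc2c(c1C#Cc3ccc(OCOC)cc3)c(=O)oc4cc(OCOC)ccc24 | intermediate
17 | 8-({[tert-butyl(dimethyl)silyl]oxy}methyl)-3-(methoxymethoxy)-7-{[4-(methoxymethoxy)phenyl]ethynyl}-6H-benzo[c]chromen-6-one | CC(C)(C)[Si](C)(C)OCc1ccc2c(c1C#Cc3ccc(OCOC)cc3)c(=O)oc4cc(OCOC)ccc24 | intermediate
18 | 4-bromophenol | Oc1ccc(Br)cc1 | starting material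
19 | 1-bromo-4-(methoxymethoxy)benzene | COCOc1ccc(Br)cc1 | intermediate
20 | [4-(methoxymethoxy)phenyl]lithium | [Li]c1ccc(OCOC)cc1 | intermediate (not isolated)
21 | lithium 2-[4-({[tert-butyl(dimethyl)silyl]oxy}methyl)-2-[4-(methoxymethoxy)benzoyl]-3-{[4-(methoxymethoxy)phenyl]ethynyl}phenyl]-5-(methoxymethoxy)phenolate | [Li+].[O-]c1cc(OCOC)ccc1-c1ccc(CO[Si](C)(C)C(C)(C)C)c(C#Cc2ccc(OCOC)cc2)c1C(=O)c1ccc(OCOC)cc1 | intermediate (not isolated)
22 | {3-({[tert-butyl(dimethyl)silyl]oxy}methyl)-6-[2-hydroxy-4-(methoxymethoxy)phenyl]-2-{[4-(methoxymethoxy)phenyl]ethynyl}phenyl}bis[4-(methoxymethoxy)phenyl]methanol | COCOc1ccc(cc1)C(O)(c1ccc(OCOC)cc1)c1c(-c2ccc(OCOC)cc2O)ccc(CO[Si](C)(C)C(C)(C)C)c1C#Cc1ccc(OCOC)cc1 | intermediate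
23 | selaginellin F, 4-[{6-(2,4-dihydroxyphenyl)-3-(hydroxymethyl)-2-[(4-hydroxyphenyl)ethynyl]phenyl}(4-hydroxyphenyl)methylidene]cyclohexa-2,5-dien-1-one | O=C1C=CC(=C(c2ccc(O)cc2)c2c(-c3ccc(O)cc3O)ccc(CO)c2C#Cc2ccc(O)cc2)C=C1 | target

## Step count and risks

Total: 15 steps. Longest linear sequence: 9 steps (1–4, 10–12, 14, 15; the dienophile branch 5, 6, 8, 9 followed by 10–12, 14, 15 is equally long).

**Step 10 (key step).** The most likely failure is thermal oligomerization of the diynal before it cycloadds. The ethoxy diene is also conjugated to the lactone carbonyl, which lowers its reactivity, and 13 has two triple bonds and an aldehyde that can react with itself at 90 °C. A minor risk is residual addition in the opposite orientation.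
Fallback, from 6 and 9, rejoining at 16: the arylethynyl group is installed by cross-coupling after ring A exists.
- Methyl propiolate is brominated (NBS, AgNO3) to methyl 3-bromoprop-2-ynoate F1, a robust dienophile.
- Heating F1 with 6 in toluene, followed by DBU, should give methyl 7-bromo-3-(methoxymethoxy)-6-oxo-6H-benzo[c]chromene-8-carboxylate F2 in the same orientation.
- Sonogashira coupling of F2 with alkyne 9 (PdCl2(PPh3)2, CuI, Et3N, 60 °C) gives methyl 3-(methoxymethoxy)-7-{[4-(methoxymethoxy)phenyl]ethynyl}-6-oxo-6H-benzo[c]chromene-8-carboxylate F3.
- LiOH in THF/H2O followed by acidification hydrolyses the methyl ester and lets the lactone close again, giving 3-(methoxymethoxy)-7-{[4-(methoxymethoxy)phenyl]ethynyl}-6-oxo-6H-benzo[c]chromene-8-carboxylic acid F4.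
- Activation of F4 with isobutyl chloroformate and N-methylmorpholine at −15 °C gives the isobutyl carbonic mixed anhydride F5, and NaBH4 reduces it, in preference to the lactone, to alcohol 16.

**Step 14.** The sequence may stop after the first aryl transfer: the intermediate lactol alkoxide may not collapse at low temperature, and ketone 21 is flanked on both sides and electron-rich. Warming to force the second addition brings the risk of silyl ether cleavage or addition to the alkyne.
Fallback, from 17, rejoining at 23: the two aryl groups are introduced separately.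
- One equivalent of 20 at −78 °C with a cold quench gives {3-({[tert-butyl(dimethyl)silyl]oxy}methyl)-6-[2-hydroxy-4-(methoxymethoxy)phenyl]-2-{[4-(methoxymethoxy)phenyl]ethynyl}phenyl}[4-(methoxymethoxy)phenyl]methanone F6.
- MOMCl and i-Pr2NEt cap the ring D phenol to give {6-[2,4-bis(methoxymethoxy)phenyl]-3-({[tert-butyl(dimethyl)silyl]oxy}methyl)-2-{[4-(methoxymethoxy)phenyl]ethynyl}phenyl}[4-(methoxymethoxy)phenyl]methanone F7.
- The organocerium reagent from 20 and CeCl3 adds to the now uncharged ketone to give {6-[2,4-bis(methoxymethoxy)phenyl]-3-({[tert-butyl(dimethyl)silyl]oxy}methyl)-2-{[4-(methoxymethoxy)phenyl]ethynyl}phenyl}bis[4-(methoxymethoxy)phenyl]methanol F8.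
- The acid treatment of step 15 converts F8 into 23.

**Step 15.** Capture of the Cq cation by the ring D ortho hydroxyl (ring closure to a cyclic ether) may be faster than loss of the phenolic proton, and the ether may persist under acid. Prolonged acid can also substitute the benzylic alcohol.
Fallback, from 22, rejoining at 23: the ring-closed isomer is made on purpose and opened under base.
- Acid treatment of 22 is driven to 6,6-bis(4-hydroxyphenyl)-8-(hydroxymethyl)-7-[(4-hydroxyphenyl)ethynyl]-6H-benzo[c]chromen-3-ol F9, which is purified as a colourless compound.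
- Aqueous NaOH in MeOH at 0 °C should open F9 by phenoxide-driven expulsion of the ring D aryloxide (the reverse of a 1,6-addition, as in the base opening of triarylmethane leuco ethers).
- Protonation of the quinone methide phenolate with cold phosphate buffer and immediate extraction gives 23 under kinetic control.

**Step 8.** Homocoupling of either partner may compete if the copper is oxidized to the divalent state, and bromoalkyne 11 can decompose during slow addition.
Fallback, from 8 and 10, rejoining at 12: aldehyde 8 is converted with CBr4 and PPh3 (first stage of the Corey–Fuchs sequence) into 1-(2,2-dibromoethenyl)-4-(methoxymethoxy)benzene F10. Palladium-catalysed coupling of F10 with propargyl alcohol 10 (Pd2(dba)3, dba = dibenzylideneacetone, tri(2-furyl)phosphine, Et3N, DMF, 80 °C) gives diynol 12 directly, without a copper acetylide or a bromoalkyne.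

## Further compounds

F1 | step 10 | methyl 3-bromoprop-2-ynoate | COC(=O)C#CBr
F2 | step 10 | methyl 7-bromo-3-(methoxymethoxy)-6-oxo-6H-benzo[c]chromene-8-carboxylate | COC(=O)c1ccc2c(c1Br)c(=O)oc1cc(OCOC)ccc12
F3 | step 10 | methyl 3-(methoxymethoxy)-7-{[4-(methoxymethoxy)phenyl]ethynyl}-6-oxo-6H-benzo[c]chromene-8-carboxylate | COC(=O)c1ccc2c(c1C#Cc1ccc(OCOC)cc1)c(=O)oc1cc(OCOC)ccc12
F4 | step 10 | 3-(methoxymethoxy)-7-{[4-(methoxymethoxy)phenyl]ethynyl}-6-oxo-6H-benzo[c]chromene-8-carboxylic acid | OC(=O)c1ccc2c(c1C#Cc1ccc(OCOC)cc1)c(=O)oc1cc(OCOC)ccc12
F5 | step 10 | 3-(methoxymethoxy)-7-{[4-(methoxymethoxy)phenyl]ethynyl}-6-oxo-6H-benzo[c]chromene-8-carboxylic (2-methylpropyl carbonic) anhydride | CC(C)COC(=O)OC(=O)c1ccc2c(c1C#Cc1ccc(OCOC)cc1)c(=O)oc1cc(OCOC)ccc12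
F6 | step 14 | {3-({[tert-butyl(dimethyl)silyl]oxy}methyl)-6-[2-hydroxy-4-(methoxymethoxy)phenyl]-2-{[4-(methoxymethoxy)phenyl]ethynyl}phenyl}[4-(methoxymethoxy)phenyl]methanone | COCOc1ccc(cc1)C(=O)c1c(-c2ccc(OCOC)cc2O)ccc(CO[Si](C)(C)C(C)(C)C)c1C#Cc1ccc(OCOC)cc1
F7 | step 14 | {6-[2,4-bis(methoxymethoxy)phenyl]-3-({[tert-butyl(dimethyl)silyl]oxy}methyl)-2-{[4-(methoxymethoxy)phenyl]ethynyl}phenyl}[4-(methoxymethoxy)phenyl]methanone | COCOc1ccc(cc1)C(=O)c1c(-c2ccc(OCOC)cc2OCOC)ccc(CO[Si](C)(C)C(C)(C)C)c1C#Cc1ccc(OCOC)cc1
F8 | step 14 | {6-[2,4-bis(methoxymethoxy)phenyl]-3-({[tert-butyl(dimethyl)silyl]oxy}methyl)-2-{[4-(methoxymethoxy)phenyl]ethynyl}phenyl}bis[4-(methoxymethoxy)phenyl]methanol | COCOc1ccc(cc1)C(O)(c1ccc(OCOC)cc1)c1c(-c2ccc(OCOC)cc2OCOC)ccc(CO[Si](C)(C)C(C)(C)C)c1C#Cc1ccc(OCOC)cc1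
F9 | step 15 | 6,6-bis(4-hydroxyphenyl)-8-(hydroxymethyl)-7-[(4-hydroxyphenyl)ethynyl]-6H-benzo[c]chromen-3-ol | OCc1ccc2c(c1C#Cc1ccc(O)cc1)C(c1ccc(O)cc1)(c1ccc(O)cc1)Oc1cc(O)ccc12
F10 | step 8 | 1-(2,2-dibromoethenyl)-4-(methoxymethoxy)benzene | COCOc1ccc(C=C(Br)Br)cc1
A1 | alternative 1 | methyl 6-(methoxymethoxy)-3-[(methoxymethoxy)methyl]-2-{[4-(triisopropylsilyloxy)phenyl]ethynyl}benzoate | COC(=O)c1c(OCOC)ccc(COCOC)c1C#Cc1ccc(O[Si](C(C)C)(C(C)C)C(C)C)cc1
A2 | alternative 1 | 2-chloro-4-(methoxymethoxy)-1-[(methoxymethoxy)methyl]benzene | COCOCc1ccc(OCOC)cc1Cl
A3 | alternative 1 | (4-ethynylphenoxy)tri(propan-2-yl)silane | C#Cc1ccc(O[Si](C(C)C)(C(C)C)C(C)C)cc1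
A4 | alternative 2 | 8-[(tert-butyldimethylsilyloxy)methyl]-3-(methoxymethoxy)-7-{[4-(methoxymethoxy)phenyl]ethynyl}-9-(trimethylsilyl)-6H-benzo[c]chromen-6-one | O=C1Oc2cc(OCOC)ccc2-c2cc([Si](C)(C)C)c(CO[Si](C)(C)C(C)(C)C)c(C#Cc3ccc(OCOC)cc3)c21
A5 | alternative 2 | 2-ethynyl-5-(methoxymethoxy)phenyl 5-[4-(methoxymethoxy)phenyl]penta-2,4-diynoate | C#Cc1ccc(OCOC)cc1OC(=O)C#CC#Cc1ccc(OCOC)cc1
A6 | alternative 2 | tert-butyl(dimethyl){[3-(trimethylsilyl)prop-2-yn-1-yl]oxy}silane | C[Si](C)(C)C#CCO[Si](C)(C)C(C)(C)C
A7 | alternative 3 | 7-hydroxy-3-(triisopropylsilyloxy)-8-[(triisopropylsilyloxy)methyl]-6H-benzo[c]chromen-6-one | O=C1Oc2cc(O[Si](C(C)C)(C(C)C)C(C)C)ccc2-c2ccc(CO[Si](C(C)C)(C(C)C)C(C)C)c(O)c21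
A8 | alternative 3 | 7-(triisopropylsilyloxy)-4H-chromen-4-one | O=c1ccoc2cc(O[Si](C(C)C)(C(C)C)C(C)C)ccc12
A9 | alternative 3 | (3Z)-1-methoxy-1,3-bis(trimethylsilyloxy)-5-(triisopropylsilyloxy)penta-1,3-diene (ketene acetal geometry not defined) | COC(O[Si](C)(C)C)=C/C(O[Si](C)(C)C)=C/CO[Si](C(C)C)(C(C)C)C(C)C
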